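In a one-step world the target made would stay target and one clock would tell the amount, but this flask has a second clock.

    substrate + partner → target, rate k1*[substrate]*[partner]^0.5 (k1 = 0.549 M⁻⁰·⁵ s⁻¹)
    target ⇌ isomer of the product (K2 = 0.64, k2 = 0.0397 s⁻¹)
    partner → decomposed reagent (k3 = 0.00213 s⁻¹)

| setting | north-east | north | east |
|---|---|---|---|
| substrate | 0.0010 M | 0.0010 M | 0.0010 M |
| partner | 1.00 mM | 2.00 mM | 4.00 mM |
| time | 25 s | 25 s | 25 s |

- "hardly changes" means that all values lie within two and a half points (for a concentration: within two and a half percent of the largest)
- run time (north-east): 25 s

- amount of target at the end, in percent of the substrate charged for north-east, north, east, in this order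
- the course of these numbers from the first flask to the last (falls all the way / rises, then falls / falls, then rises / hardly changes / rises all the way)

Holding c(partner) steady makes the first step a first-order decay of substrate (pseudo-first-order). But partner is used one for one with substrate, so I hold it at its charge less half of what a first pass at the charge would use, and the lifetimes of substrate come to 63.5 s in north-east, 43.3 s in north and 29.9 s in east. By my reckoning, then, the amount turned into target or isomer by the end is 32.6% in north-east, 43.9% in north and 56.7% in east.

Two colleagues dispute how much of that is still target. The first points out that the exchange has a relaxation half-life of 6.81 s, which fits 3.67 times into the run. So target should stand at its equilibrium share of 61.0%, giving 19.9%, 26.8% and 34.6%.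

The second answers that material keeps arriving, and the late arrivals have had little time to move. The clock to count is the lag, one over the forward and backward rate constants of the exchange added together, 9.83 s. The rule is that the isomer stands at its equilibrium share, 39.0%, of what had been made one lag earlier. I take this side: that isomer comes to 8.30%, 11.5% and 15.5%, and subtracting it gives me 24 percentage points, 32 points and 41 points of target, so the course I commit to is rises all the way.

The forecast, made by someone who saw the problem but no run, gives 23.5%, 31.7% and 40.8%, rises all the way, a little lower than my row, on the ground that the exchange “relaxes in about 10 s and pulls the mixture toward roughly 61% target”.

The simulation gives 23.6%, 31.7% and 40.7%, rises all the way. Each value is lower than my row and higher than the equilibrium row.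

In east, the exchange and the short time together hold target down. With the exchange removed, target in east ends at 56.0%, and at 250 s it reaches 60.9% in east, the first colleague's share, so that view holds in east at that late time. The lag reads the isomer: in east, 15.3% divided by 39.0% means 39.2% made by 15.2 s, between 34.4% at 12.5 s and 56.0% at the end. In north-east, 8.51% gives 21.8%, between 18.5% at 12.5 s and 32.1% at the end.

(The rate constants are those of an exercise; the result is computed.)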